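**Plan**
- Numbering follows the heavy atoms of the target SMILES: ring A is the lactone (C18, C19, C20, O22, C23, C26), ring B the cycloheptadiene (C15, C16, C18, C26, C27, C28, C29), ring C is C5/C29/C15/C14/C12/C31 and ring D is C5/C6/C7/C10/C12/C31.
- Retrosynthesis cuts the epoxide oxygen O33, then O22–C20 and C18–C19 (lactone and acetate unit), the two C23 methyls, C26=C27 and C18–C26 (ring B), C7–O9 and C7–C8, C31=C32, C10–C12 (ring D), and finally C5–C6 with C28–C29, the C5 ester and the C12 methyl, back to ring C from verbenone.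
- Forward order: ring C from verbenone by cyclobutane cleavage; the C29/C5 quaternary pair; ring D by aldol; C31 methylidene and the C7 methyl and oxygen; ring B by metathesis; ring A by lactonisation; the epoxide last.
- Stereochemistry: C15 comes from verbenone, C29 is set anti to C15, C5 anti to the axial C30 methyl, C12 by the tether, C7 by two successive exo attacks (carbon, then oxygen), and C31 by oxygen delivery from the C7 hydroxyl.

Key step: step 5

Remark: (1R,5R)-verbenone 1, allylmagnesium bromide 7 (ether solution) and acrolein 8 are taken as commercial.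
Remark: C12 in 4–10 is drawn as the epimer expected from methylation anti to the isopropenyl group and C7 in 15 as the exo-methyl epimer; C10 in 11 and 12, and C16 and C18 in 19–26, are carried as mixtures and written without descriptors; each of these centres is reset or becomes trigonal before the target.

**Step 1**
Reactants: 1 (1R,5R)-verbenone
Product: 2 (4S)-5-methyl-4-(prop-1-en-2-yl)cyclohexa-1,5-dien-1-yl acetate
Conditions: Ac2O, BF3·OEt2, Zn(OAc)2, 0 °C to rt
Reagents that add atoms: acetic anhydride, CC(=O)OC(C)=O
Why: Lewis-acid activation of the enone lets the strained cyclobutane bond between the carbonyl α-carbon and the gem-dimethyl carbon ionise to a tertiary cation and a dienolate (acid-induced cyclobutane fragmentation of a pinane ketone), proton loss gives the isopropenyl group and O-acetylation the dienyl acetate, while the remaining verbenone stereocentre is untouched and becomes C15.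

**Step 2**
Reactants: 2 (4S)-5-methyl-4-(prop-1-en-2-yl)cyclohexa-1,5-dien-1-yl acetate
Product: 4 (4S,6R)-3,6-dimethyl-4-(prop-1-en-2-yl)cyclohex-2-en-1-one, via lithium dienolate 3 (not isolated)
Conditions: MeLi (2.1 equiv), THF, 0 °C; then MeI, −78 to 0 °C
Reagents that add atoms: iodomethane, CI
Why: Methyllithium cleaves the enol acetate to the regiodefined cross-conjugated lithium dienolate (enol ester cleavage followed by enolate alkylation), which should be methylated at the α′ carbon C12 from the face away from the pseudoaxial isopropenyl group, a configuration without consequence because C12 is re-enolised in step 6.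

**Step 3**
Reactants: 4 (4S,6R)-3,6-dimethyl-4-(prop-1-en-2-yl)cyclohex-2-en-1-one
Product: 5 (4S,6R)-2-iodo-3,6-dimethyl-4-(prop-1-en-2-yl)cyclohex-2-en-1-one
Conditions: I2, pyridine, DMAP (catalytic), CH2Cl2, rt
Reagents that add atoms: iodine, II
Why: Conjugate addition of the pyridine base, iodination of the resulting enolate and elimination (α-iodination of an enone) functionalise C5 without touching the α′ or γ centres.

**Step 4**
Reactants: 5 (4S,6R)-2-iodo-3,6-dimethyl-4-(prop-1-en-2-yl)cyclohex-2-en-1-one
Product: 6 methyl (3S,5R)-2,5-dimethyl-6-oxo-3-(prop-1-en-2-yl)cyclohex-1-ene-1-carboxylate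
Conditions: Pd(OAc)2, PPh3, CO (1 atm), MeOH, iPr2NEt, DMF, 40 °C
Reagents that add atoms: carbon monoxide, [C-]#[O+]; methanol, CO
Why: Oxidative addition of the alkenyl iodide to zerovalent palladium, CO insertion and methanolysis of the acylpalladium (palladium-catalysed alkoxycarbonylation) install the ester at C5, and the mild base and short contact time are chosen because the C15 hydrogen of the product is vinylogously acidic.

**Step 5**
Reactants: 6 methyl (3S,5R)-2,5-dimethyl-6-oxo-3-(prop-1-en-2-yl)cyclohex-1-ene-1-carboxylate; 7 allylmagnesium bromide; 8 acrolein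
Product: 10 methyl (1R,2S,3S,5R)-2,5-dimethyl-6-oxo-1-(3-oxopropyl)-2-(prop-2-en-1-yl)-3-(prop-1-en-2-yl)cyclohexane-1-carboxylate, via magnesium enolate 9 (not isolated)
Conditions: CuBr·SMe2 (20 mol%), THF, −78 °C, slow addition of 7; then 8 (3 equiv), −78 to −30 °C; aqueous NH4Cl
Reagents that add atoms: none
Why: Transmetalation of 7 with CuBr·SMe2 gives an allylcopper species that adds 1,4 to the alkylidene β-keto ester, and the chelated magnesium enolate 9 then adds to the β-carbon of acrolein, the aldehyde enolate being protonated on work-up. The closest known reaction type is the organocopper conjugate addition to 2-alkoxycarbonyl cycloalkenones with trapping of the enolate by a carbon electrophile in the same flask (three-component coupling). No ring closes in this step. C29 is set by C15: allylic strain with the C30 methyl holds the isopropenyl group pseudoaxial, and the allyl group enters axially on the opposite face. C5 is set by C29: in the reactive half-chair of 9 the isopropenyl and allyl groups are equatorial and the C30 methyl is axial, so acrolein should approach axially, anti to that methyl, which places C6 cis to the allyl group. The step needs 1,4- over 1,2-addition (secured by copper and the double activation), C- over O-alkylation and conjugate over carbonyl attack on acrolein (secured by the soft, stabilised enolate), and the two facial selectivities just named.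

**Step 6**
Reactants: 10 methyl (1R,2S,3S,5R)-2,5-dimethyl-6-oxo-1-(3-oxopropyl)-2-(prop-2-en-1-yl)-3-(prop-1-en-2-yl)cyclohexane-1-carboxylate
Product: 11 methyl 6-hydroxy-2,5-dimethyl-9-oxo-2-(prop-2-en-1-yl)-3-(prop-1-en-2-yl)bicyclo[3.3.1]nonane-1-carboxylate (ring C/D hydroxy ketone)
Conditions: 2 M aqueous HCl, THF, rt
Reagents that add atoms: none
Why: Acid-catalysed enolisation of the C31 ketone, possible only toward C12, and attack of the enol on the protonated aldehyde (intramolecular aldol addition) close ring D, and the tether on C5 forces the new C12–C10 bond onto the face of C6, which fixes the C12 quaternary centre whatever the earlier configuration there.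

**Step 7**
Reactants: 11 ring C/D hydroxy ketone
Product: 12 C31-methylidene alcohol (9-methylidene analogue of 11)
Conditions: Zn, CH2Br2, TiCl4, THF/CH2Cl2, 0 °C to rt
Reagents that add atoms: dibromomethane, BrCBr
Why: Methylenation with the gem-dimetallic reagent from Zn, CH2Br2 and TiCl4 (Takai–Lombardo methylenation) is non-basic, so neither retro-aldol nor retro-Claisen cleavage should intervene, it tolerates the free hydroxyl and the ester, and it is placed here because the non-enolisable C31 carbonyl is the only ketone in the molecule at this stage.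

**Step 8**
Reactants: 12 C31-methylidene alcohol
Product: 13 methyl 2,5-dimethyl-9-methylidene-6-oxo-2-(prop-2-en-1-yl)-3-(prop-1-en-2-yl)bicyclo[3.3.1]nonane-1-carboxylate (C10 ketone)
Conditions: Dess–Martin periodinane, NaHCO3, CH2Cl2, rt
Reagents that add atoms: none
Why: Dess–Martin oxidation of the secondary alcohol gives the C10 ketone under buffered neutral conditions that leave the three alkenes untouched.

**Step 9**
Reactants: 13 C10 ketone
Product: 15 C7-methyl ketone (7-exo-methyl derivative of 13), via lithium enolate 14 (not isolated)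
Conditions: LiN(iPr)2, THF, −78 °C; then MeI, −78 to −20 °C
Reagents that add atoms: iodomethane, CI
Why: C7 is the only enolisable position, so kinetic deprotonation and enolate alkylation put the methyl group there, entering from the exo face of ring D away from ring C, and this configuration is erased again in step 10.

**Step 10**
Reactants: 15 C7-methyl ketone
Product: 17 triethylsilyl enol ether (C7=C10–OSiEt3), via potassium enolate 16 (not isolated)
Conditions: KN(SiMe3)2, THF, −78 to 0 °C; then Et3SiCl, −78 °C
Reagents that add atoms: chlorotriethylsilane, CC[Si](Cl)(CC)CC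
Why: The last C7 hydrogen is the only acidic one in the molecule, so it can be removed under forcing conditions and the enolate O-silylated (enolate trapping) to a tetrasubstituted enol ether that lies away from the bridgehead and is unstrained.

**Step 11**
Reactants: 17 triethylsilyl enol ether
Product: 19 C7-triethylsilyloxy ketone with the isopropenyl group epoxidised (2-methyloxiran-2-yl on C15), via silyloxy ketone 18 (not isolated)
Conditions: mCPBA (2.2 equiv), NaHCO3, CH2Cl2, −20 to 0 °C
Reagents that add atoms: 3-chloroperoxybenzoic acid, OOC(=O)c1cccc(Cl)c1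
Why: The electron-rich enol ether is epoxidised first from the exo face and rearranges with silyl migration to the α-silyloxy ketone (Rubottom oxidation), which sets C7 with oxygen exo and methyl endo, and the second equivalent should epoxidise the 1,1-disubstituted isopropenyl group in preference to the monosubstituted allyl group and the shielded, electron-poor C31 methylidene (peracid epoxidation).

**Step 12**
Reactants: 19 silyloxy ketone epoxide
Product: 20 aldehyde (1-oxopropan-2-yl on C15; C18 is the formyl carbon)
Conditions: BF3·OEt2 (0.3 equiv), CH2Cl2, −78 °C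
Reagents that add atoms: none
Why: Lewis-acid opening of the 2,2-disubstituted epoxide to the tertiary cation and 1,2-hydride shift (Meinwald rearrangement) give the aldehyde, and the new C16 centre is of no consequence because it becomes an alkene carbon in step 18.

**Step 13**
Reactants: 20 aldehyde
Product: 21 Baylis–Hillman-type adduct (C15 bears CH(CH3)–CH(OH)–C(=CH2)CO2Me)
Conditions: iBu2AlH, N-methylmorpholine N-oxide, methyl propiolate, THF, 0 °C; then 20, 0 °C to rt; aqueous potassium sodium tartrate
Reagents that add atoms: methyl propiolate, C#CC(=O)OC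
Why: Hydroalumination of methyl propiolate gives the α-aluminated acrylate, which adds to the hindered aldehyde to give the product of a Baylis–Hillman reaction (vinylalumination of an aldehyde), forms the C18–C26 bond and should ignore the shielded C10 ketone, the C18 carbinol mixture being oxidised in step 16.

**Step 14**
Reactants: 21 Baylis–Hillman-type adduct
Product: 22 ring B cycloheptene (C18 hydroxyl; C26 methyl ester; C26=C27)
Conditions: second-generation Grubbs catalyst (10 mol%), toluene, 80 °C
Reagents that add atoms: none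
Why: Ring-closing metathesis between the allyl group and the acrylate methylene forms the trisubstituted C26=C27 bond and the seven-membered ring B, trans-fused because both tethers are equatorial on ring C, while the C31 methylidene between two quaternary carbons should not enter the catalytic cycle.

**Step 15**
Reactants: 22 ring B cycloheptene
Product: 24 diol (C18 secondary hydroxyl; C23 tertiary hydroxyl), via methyl ketone 23 (not isolated)
Conditions: MeMgBr (5 equiv), THF, −40 to 0 °C; aqueous NH4Cl
Reagents that add atoms: methylmagnesium bromide, C[Mg]Br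
Why: Double Grignard addition to the conjugated ester builds the C23 carbinol through the acetyl intermediate, which reacts at the carbonyl carbon, while the C3 ester and the C10 ketone, each flanked by fully substituted carbons, should stay untouched.

**Step 16**
Reactants: 24 diol
Product: 25 hydroxy enone (C18 ketone; C23 hydroxyl)
Conditions: Dess–Martin periodinane, NaHCO3, CH2Cl2, 0 °C to rt
Reagents that add atoms: none
Why: Dess–Martin oxidation converts the secondary allylic alcohol into the cycloheptenone and cannot oxidise the tertiary alcohol.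

**Step 17**
Reactants: 25 hydroxy enone
Product: 26 bis(triethylsilyl) enone (C7 and C23 silyl ethers)
Conditions: Et3SiOTf, 2,6-lutidine, CH2Cl2, −78 to 0 °C
Reagents that add atoms: triethylsilyl trifluoromethanesulfonate, CC[Si](CC)(CC)OS(=O)(=O)C(F)(F)F
Why: Silylation of the tertiary alcohol with the silyl triflate and a hindered pyridine base (silyl ether formation) removes the only hydroxyl proton before the enolate chemistry of step 18.

**Step 18**
Reactants: 26 bis(triethylsilyl) enone
Product: 28 dienyl triflate (C16=C18–OTf; C26=C27), via potassium dienolate 27 (not isolated)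
Conditions: KN(SiMe3)2, THF, −78 °C; then PhNTf2, −78 to −40 °C
Reagents that add atoms: N-phenylbis(trifluoromethanesulfonimide), FC(F)(F)S(=O)(=O)N(c1ccccc1)S(=O)(=O)C(F)(F)F
Why: C16 carries the only α-hydrogen of the enone, so kinetic deprotonation there, in preference to the γ position C28, and O-sulfonylation (enol triflate formation) fix the C16=C18 double bond and remove the C16 stereocentre.

**Step 19**
Reactants: 28 dienyl triflate
Product: 29 diene ester (C18–CH2CO2Me)
Conditions: BrZnCH2CO2Me (from BrCH2CO2Me and Zn, THF), Pd(PPh3)4 (10 mol%), THF, 60 °C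
Reagents that add atoms: bromo(2-methoxy-2-oxoethyl)zinc, COC(=O)C[Zn]Br
Why: Oxidative addition of the dienyl triflate to zerovalent palladium, transmetalation with the zinc ester enolate and reductive elimination (Negishi coupling of a Reformatsky reagent with an alkenyl triflate) attach the acetate unit to C18 directly as the β,γ-unsaturated ester, so the diene never has to be moved out of conjugation with the carbonyl group.

**Step 20**
Reactants: 29 diene ester
Product: 31 C31-methylidene lactone (rings A–D complete; free C7 hydroxyl), via dihydroxy ester 30 (not isolated)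
Conditions: 48% aqueous HF, MeCN, 0 °C to rt
Reagents that add atoms: none
Why: Aqueous HF cleaves both triethylsilyl ethers, and the freed tertiary hydroxyl, held next to the ester by the cisoid diene and helped by the gem-dimethyl effect, should close the six-membered lactone (acid-catalysed lactonisation) under acidity too weak to protonate the diene.

**Step 21**
Reactants: 31 C31-methylidene lactone
Product: 32 CNP0605450.1 (target)
Conditions: VO(acac)2 (10 mol%), t-BuOOH, CH2Cl2, 0 °C to rt
Reagents that add atoms: tert-butyl hydroperoxide, CC(C)(C)OO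
Why: The vanadium alkoxide of the C7 hydroxyl, which sits over the ring-D face of the C31 methylidene, should deliver the peroxide oxygen intramolecularly (hydroxyl-directed epoxidation), so the epoxide oxygen ends syn to ring D as in the target while the diene, which has no directing group, is left alone.

**Compound list**
1 | (1R,5R)-verbenone | CC1=CC(=O)[C@@H]2C[C@H]1C2(C)C | starting material
2 | (4S)-5-methyl-4-(prop-1-en-2-yl)cyclohexa-1,5-dien-1-yl acetate | CC(=O)OC1=CC[C@@H](C(C)=C)C(C)=C1 | intermediate
3 | lithium dienolate of (4S)-3-methyl-4-(prop-1-en-2-yl)cyclohex-2-en-1-one (not isolated) | [Li]OC1=CC[C@@H](C(C)=C)C(C)=C1 | intermediate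
4 | (4S,6R)-3,6-dimethyl-4-(prop-1-en-2-yl)cyclohex-2-en-1-one | C[C@@H]1C[C@@H](C(C)=C)C(C)=CC1=O | intermediate
5 | (4S,6R)-2-iodo-3,6-dimethyl-4-(prop-1-en-2-yl)cyclohex-2-en-1-one | C[C@@H]1C[C@@H](C(C)=C)C(C)=C(I)C1=O | intermediate
6 | methyl (3S,5R)-2,5-dimethyl-6-oxo-3-(prop-1-en-2-yl)cyclohex-1-ene-1-carboxylate | COC(=O)C1=C(C)[C@H](C(C)=C)C[C@@H](C)C1=O | intermediate
7 | allylmagnesium bromide | C=CC[Mg]Br | starting material
8 | acrolein | C=CC=O | starting material
9 | bromomagnesium enolate of methyl (2S,3S,5R)-2,5-dimethyl-6-oxo-2-(prop-2-en-1-yl)-3-(prop-1-en-2-yl)cyclohexane-1-carboxylate (not isolated) | COC(=O)C1=C(O[Mg]Br)[C@H](C)C[C@@H](C(C)=C)[C@]1(C)CC=C | intermediate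
10 | methyl (1R,2S,3S,5R)-2,5-dimethyl-6-oxo-1-(3-oxopropyl)-2-(prop-2-en-1-yl)-3-(prop-1-en-2-yl)cyclohexane-1-carboxylate | COC(=O)[C@@]1(CCC=O)C(=O)[C@H](C)C[C@@H](C(C)=C)[C@]1(C)CC=C | intermediate
11 | ring C/D hydroxy ketone (C10 carbinol epimers) | COC(=O)[C@]12CCC(O)[C@](C)(C[C@@H](C(C)=C)[C@]1(C)CC=C)C2=O | intermediate
12 | C31-methylidene alcohol | COC(=O)[C@]12CCC(O)[C@](C)(C[C@@H](C(C)=C)[C@]1(C)CC=C)C2=C | intermediate
13 | C10 ketone with C31 methylidene | COC(=O)[C@]12CCC(=O)[C@](C)(C[C@@H](C(C)=C)[C@]1(C)CC=C)C2=C | intermediate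
14 | lithium C7=C10 enolate of 13 (not isolated) | COC(=O)[C@]12CC=C(O[Li])[C@](C)(C[C@@H](C(C)=C)[C@]1(C)CC=C)C2=C | intermediate
15 | C7-methyl ketone (exo methyl) | COC(=O)[C@]12C[C@@H](C)C(=O)[C@](C)(C[C@@H](C(C)=C)[C@]1(C)CC=C)C2=C | intermediate
16 | potassium enolate of 15 (not isolated) | COC(=O)[C@]12CC(C)=C(O[K])[C@](C)(C[C@@H](C(C)=C)[C@]1(C)CC=C)C2=C | intermediate
17 | triethylsilyl enol ether of 15 | COC(=O)[C@]12CC(C)=C(O[Si](CC)(CC)CC)[C@](C)(C[C@@H](C(C)=C)[C@]1(C)CC=C)C2=C | intermediate
18 | C7-triethylsilyloxy ketone with intact isopropenyl group (not isolated) | COC(=O)[C@]12C[C@@](C)(O[Si](CC)(CC)CC)C(=O)[C@](C)(C[C@@H](C(C)=C)[C@]1(C)CC=C)C2=C | intermediate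
19 | C7-triethylsilyloxy ketone with 2-methyloxiran-2-yl on C15 | COC(=O)[C@]12C[C@@](C)(O[Si](CC)(CC)CC)C(=O)[C@](C)(C[C@@H](C3(C)CO3)[C@]1(C)CC=C)C2=C | intermediate
20 | aldehyde (1-oxopropan-2-yl on C15) | COC(=O)[C@]12C[C@@](C)(O[Si](CC)(CC)CC)C(=O)[C@](C)(C[C@@H](C(C)C=O)[C@]1(C)CC=C)C2=C | intermediate
21 | Baylis–Hillman-type adduct | COC(=O)[C@]12C[C@@](C)(O[Si](CC)(CC)CC)C(=O)[C@](C)(C[C@@H](C(C)C(O)C(=C)C(=O)OC)[C@]1(C)CC=C)C2=C | intermediate
22 | ring B cycloheptene (C18 hydroxyl, C26 methyl ester) | COC(=O)[C@]12C[C@@](C)(O[Si](CC)(CC)CC)C(=O)[C@](C)(C[C@H]3C(C)C(O)C(C(=O)OC)=CC[C@@]31C)C2=C | intermediate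
23 | C26 acetyl intermediate (not isolated) | COC(=O)[C@]12C[C@@](C)(O[Si](CC)(CC)CC)C(=O)[C@](C)(C[C@H]3C(C)C(O)C(C(C)=O)=CC[C@@]31C)C2=C | intermediate
24 | diol (C18 and C23 hydroxyls) | COC(=O)[C@]12C[C@@](C)(O[Si](CC)(CC)CC)C(=O)[C@](C)(C[C@H]3C(C)C(O)C(C(C)(C)O)=CC[C@@]31C)C2=C | intermediate
25 | hydroxy enone (C18 ketone, C23 hydroxyl) | COC(=O)[C@]12C[C@@](C)(O[Si](CC)(CC)CC)C(=O)[C@](C)(C[C@H]3C(C)C(=O)C(C(C)(C)O)=CC[C@@]31C)C2=C | intermediate
26 | bis(triethylsilyl) enone | COC(=O)[C@]12C[C@@](C)(O[Si](CC)(CC)CC)C(=O)[C@](C)(C[C@H]3C(C)C(=O)C(C(C)(C)O[Si](CC)(CC)CC)=CC[C@@]31C)C2=C | intermediate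
27 | potassium dienolate of 26 (not isolated) | COC(=O)[C@]12C[C@@](C)(O[Si](CC)(CC)CC)C(=O)[C@](C)(C[C@H]3C(C)=C(O[K])C(C(C)(C)O[Si](CC)(CC)CC)=CC[C@@]31C)C2=C | intermediate
28 | dienyl triflate | COC(=O)[C@]12C[C@@](C)(O[Si](CC)(CC)CC)C(=O)[C@](C)(C[C@H]3C(C)=C(OS(=O)(=O)C(F)(F)F)C(C(C)(C)O[Si](CC)(CC)CC)=CC[C@@]31C)C2=C | intermediate
29 | diene ester (C18–CH2CO2Me) | COC(=O)[C@]12C[C@@](C)(O[Si](CC)(CC)CC)C(=O)[C@](C)(C[C@H]3C(C)=C(CC(=O)OC)C(C(C)(C)O[Si](CC)(CC)CC)=CC[C@@]31C)C2=C | intermediate
30 | dihydroxy ester (not isolated) | COC(=O)[C@]12C[C@@](C)(O)C(=O)[C@](C)(C[C@H]3C(C)=C(CC(=O)OC)C(C(C)(C)O)=CC[C@@]31C)C2=C | intermediate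
31 | C31-methylidene lactone | COC(=O)[C@]12C[C@@](C)(O)C(=O)[C@](C)(C[C@H]3C(C)=C4CC(=O)OC(C)(C)C4=CC[C@@]31C)C2=C | intermediate
32 | CNP0605450.1 | COC(=O)[C@]12C[C@@](C)(O)C(=O)[C@](C)(C[C@H]3C(C)=C4CC(=O)OC(C)(C)C4=CC[C@@]31C)[C@]21CO1 | target

**Totals**
Total step count: 21. Longest linear sequence: 21 steps (1 to 32).

**Steps most likely to fail**

Step 5. The chelated magnesium enolate may add to acrolein too slowly, so that acrolein polymerises, or the face selection at C5 may be poor. The fallback sets out from 6 and 7 and comes back at 10. The conjugate addition alone is run and quenched with aqueous NH4Cl to give the β-keto ester methyl (2S,3S,5R)-2,5-dimethyl-6-oxo-2-(prop-2-en-1-yl)-3-(prop-1-en-2-yl)cyclohexane-1-carboxylate F1. F1 is then added to acrolein 8 under a cinchona-alkaloid-derived bifunctional amine catalyst, a known catalytic Michael addition of α-substituted β-keto esters to enals. The face at C5 is then chosen by the catalyst in a separate step, and the matched pseudoenantiomer of the catalyst should give 10.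

Step 19. Transmetalation and reductive elimination at the dienyl triflate, which is flanked on both sides by fully substituted carbons, may lose out to reduction or hydrolysis of the triflate. The fallback sets out from 25 and comes back at 31. The tertiary C23 hydroxyl of 25 is acylated with diethylphosphonoacetic acid (DCC, DMAP) to the phosphonoacetate F2. An intramolecular Horner–Wadsworth–Emmons reaction onto the C18 ketone (LiCl, DBU, MeCN) closes ring A as the conjugated lactone F3, with C18=C19 and a hydrogen on C16. Deprotonation at C16 (LiN(iPr)2, THF/HMPA, −78 °C) and kinetic α-protonation with AcOH move the double bond to C16=C18 and give the triethylsilyl-protected lactone F4. Aqueous HF in MeCN then gives 31.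

Step 21. Oxygen transfer from the vanadium peroxide to the shielded, electron-poor methylidene may be slow, which leaves time for oxidation of the diene or of the C19 methylene. The fallback sets out from 25 and comes back at 32; it makes the epoxide before the diene exists. The C7 silyl ether of 25 is cleaved with HF·pyridine to the dihydroxy enone F5. mCPBA, guided by hydrogen bonding to the C7 hydroxyl and unreactive toward the enone, gives the spiro-epoxide F6. Both hydroxyls are silylated (Et3SiOTf, 2,6-lutidine) to the bis(triethylsilyl) epoxide F7. Enol triflate formation as in step 18 gives the epoxy dienyl triflate F8, and the coupling of step 19 gives the epoxy diene ester F9. Bu4NF buffered with AcOH removes both silyl groups, the lactone closes, and 32 is obtained.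

**Further compounds**
F1 | step 5 | methyl (2S,3S,5R)-2,5-dimethyl-6-oxo-2-(prop-2-en-1-yl)-3-(prop-1-en-2-yl)cyclohexane-1-carboxylate | COC(=O)C1C(=O)[C@H](C)C[C@@H](C(C)=C)[C@]1(C)CC=C
F2 | step 19 | phosphonoacetate of 25 | COC(=O)[C@]12C[C@@](C)(O[Si](CC)(CC)CC)C(=O)[C@](C)(C[C@H]3C(C)C(=O)C(C(C)(C)OC(=O)CP(=O)(OCC)OCC)=CC[C@@]31C)C2=C
F3 | step 19 | conjugated lactone | COC(=O)[C@]12C[C@@](C)(O[Si](CC)(CC)CC)C(=O)[C@](C)(C[C@H]3C(C)C4=CC(=O)OC(C)(C)C4=CC[C@@]31C)C2=C
F4 | step 19 | triethylsilyl-protected lactone | COC(=O)[C@]12C[C@@](C)(O[Si](CC)(CC)CC)C(=O)[C@](C)(C[C@H]3C(C)=C4CC(=O)OC(C)(C)C4=CC[C@@]31C)C2=C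
F5 | step 21 | dihydroxy enone | COC(=O)[C@]12C[C@@](C)(O)C(=O)[C@](C)(C[C@H]3C(C)C(=O)C(C(C)(C)O)=CC[C@@]31C)C2=C
F6 | step 21 | spiro-epoxide | COC(=O)[C@]12C[C@@](C)(O)C(=O)[C@](C)(C[C@H]3C(C)C(=O)C(C(C)(C)O)=CC[C@@]31C)[C@]21CO1
F7 | step 21 | bis(triethylsilyl) epoxide | COC(=O)[C@]12C[C@@](C)(O[Si](CC)(CC)CC)C(=O)[C@](C)(C[C@H]3C(C)C(=O)C(C(C)(C)O[Si](CC)(CC)CC)=CC[C@@]31C)[C@]21CO1
F8 | step 21 | epoxy dienyl triflate | COC(=O)[C@]12C[C@@](C)(O[Si](CC)(CC)CC)C(=O)[C@](C)(C[C@H]3C(C)=C(OS(=O)(=O)C(F)(F)F)C(C(C)(C)O[Si](CC)(CC)CC)=CC[C@@]31C)[C@]21CO1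
F9 | step 21 | epoxy diene ester | COC(=O)[C@]12C[C@@](C)(O[Si](CC)(CC)CC)C(=O)[C@](C)(C[C@H]3C(C)=C(CC(=O)OC)C(C(C)(C)O[Si](CC)(CC)CC)=CC[C@@]31C)[C@]21CO1
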